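**Plan**
- Retrosynthesis: the C3–OCH3 bond is cut first (O-methylation of a flavonol), and the C3–O bond is traced back to a C3–I bond.
- Next the O1–C2 bond of the pyranone ring (ring C) is cut together with C3–I, which opens the flavone to a pentamethoxyphenyl alkynyl ketone. The C4–C4a bond is then cut to pentamethoxyphenyllithium and the Weinreb amide of phenylpropiolic acid.
- Pentamethoxybenzene is traced to 1,2,3,4-tetramethoxybenzene through bromination and copper-catalysed methoxylation.
- Forward: rings A and B are bought, the three-carbon chain is joined at C4–C4a, ring C closes by 6-endo-dig iodocyclization with loss of one methyl group, and C3–I becomes C3–OH and then C3–OCH3.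
- Enabling feature: ring A carries oxygen on C5, C6, C7, C8 and C8a, so O1 (on C8a) and the C5 methoxyl oxygen are the two equivalent ortho oxygens of a symmetric pentamethoxybenzoyl group. Either one can become the ring oxygen and the other remains as the C5 methoxyl.
- Stereochemistry: the target has no stereogenic element, so nothing has to be set or preserved.

Key step: step 5

Assumption: the target is achiral, so "single enantiomer" is read as the single constitution shown; no stereocontrol is required.

**Route**

Step 1
Reactants: 1 1,2,3,4-tetramethoxybenzene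
Product: 2 1-bromo-2,3,4,5-tetramethoxybenzene
Conditions: NBS (1.0 equiv), MeCN, 0 °C → rt, dark
Reagents that add atoms: N-bromosuccinimide, O=C1CCC(=O)N1Br
Why: Electrophilic aromatic bromination; the two free positions of 1 are equivalent (each ortho to one methoxyl and para to another), so monobromination with one equivalent of NBS can give only one isomer.

Step 2
Reactants: 2 1-bromo-2,3,4,5-tetramethoxybenzene
Product: 3 pentamethoxybenzene
Conditions: NaOMe (25 wt% in MeOH, 5 equiv), CuBr (10 mol%), DMF, 110 °C
Reagents that add atoms: sodium methoxide, [Na+].[O-]C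
Why: Ullmann-type copper(I)-catalysed methoxylation of an aryl bromide; electron-rich o-methoxy bromoarenes are standard substrates and 2 has no other leaving group or acidic site.

Step 3
Reactants: 4 3-phenylprop-2-ynoic acid (phenylpropiolic acid)
Product: 5 N-methoxy-N-methyl-3-phenylprop-2-ynamide
Conditions: MeNHOMe·HCl, EDC·HCl, N-methylmorpholine, CH2Cl2, 0 °C → rt
Reagents that add atoms: N,O-dimethylhydroxylamine hydrochloride, CNOC.Cl
Why: Carbodiimide-mediated amide coupling (Weinreb amide formation); the weakly nucleophilic N,O-dimethylhydroxylamine should acylate at nitrogen at 0 °C without adding to the conjugated alkyne.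

Step 4
Reactants: 3 pentamethoxybenzene; 5 N-methoxy-N-methyl-3-phenylprop-2-ynamide
Product: 8 1-(2,3,4,5,6-pentamethoxyphenyl)-3-phenylprop-2-yn-1-one, via pentamethoxyphenyllithium 6 (not isolated), via lithium hemiaminal alkoxide adduct 7 (not isolated)
Conditions: n-BuLi (1.05 equiv), THF, 0 °C; then 5, −78 → −40 °C; inverse quench into cold 1 M HCl
Reagents that add atoms: none
Why: Directed ortho-lithiation removes the only ring hydrogen, which lies between two methoxyls, and the aryllithium acylates the Weinreb amide through a chelated tetrahedral adduct that cannot take up a second aryl group (Weinreb ketone synthesis), while the inverse acidic quench protonates the liberated amine before it can add to the ynone.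

Step 5
Reactants: 8 1-(2,3,4,5,6-pentamethoxyphenyl)-3-phenylprop-2-yn-1-one; 9 iodine monochloride
Product: 10 3-iodo-5,6,7,8-tetramethoxy-2-phenyl-4H-chromen-4-one (3-iodo-5,6,7,8-tetramethoxyflavone)
Conditions: ICl (1.5 equiv, 1 M in CH2Cl2), CH2Cl2, −78 °C → rt; aq. Na2S2O3
Reagents that add atoms: iodine monochloride 9, ClI
Why: Iodine monochloride should activate the ynone triple bond as an iodonium ion, the oxygen of one ortho methoxyl attacks the phenyl-bearing carbon, and chloride then removes the methyl group from the resulting aryl methyl oxonium ion by SN2 displacement to give the neutral 3-iodopyranone and chloromethane. The closest known reaction type is the iodine monochloride-induced demethylative cyclization of 2-methoxyaryl alkynyl ketones to 3-iodochromones and 3-iodoflavones (electrophilic iodocyclization). The one ring that closes, pyranone ring C, forms in the 6-endo-dig mode through the O1–C2 bond, with the C3–I bond made in the same event. No stereocentre is created. The step needs 6-endo over 5-exo closure and alkyne activation in preference to attack on the electron-rich arene; the first is secured by the carbonyl and phenyl groups, which together place the positive charge on the distal alkyne carbon, and the second by the absence of any C–H on the pentamethoxyphenyl ring. The two ortho methoxyls are equivalent by symmetry, so no regiochemical choice arises.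

Step 6
Reactants: 10 3-iodo-5,6,7,8-tetramethoxy-2-phenyl-4H-chromen-4-one
Product: 13 3-hydroxy-5,6,7,8-tetramethoxy-2-phenyl-4H-chromen-4-one, via flavon-3-ylmagnesium chloride 11 (not isolated), via dimethyl flavon-3-ylboronate 12 (not isolated)
Conditions: iPrMgCl·LiCl (1.1 equiv), THF, −40 °C; B(OMe)3, −40 → 0 °C; 30% H2O2, AcOH, 0 °C → rt
Reagents that add atoms: hydrogen peroxide, OO
Why: Iodine–magnesium exchange of the electron-poor alkenyl iodide (turbo-Grignard exchange) should outrun carbonyl addition at −40 °C, the C3–magnesium species is borylated by trimethyl borate, and peroxide-induced 1,2-migration from boron to oxygen gives the flavonol, the same borate–peroxide oxidation that is used on C3-metalated flavones.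

Step 7
Reactants: 13 3-hydroxy-5,6,7,8-tetramethoxy-2-phenyl-4H-chromen-4-one
Product: 14 3,5,6,7,8-pentamethoxy-2-phenyl-4H-chromen-4-one (3,5,6,7,8-pentamethoxyflavone)
Conditions: MeI (3 equiv), K2CO3, acetone, reflux
Reagents that add atoms: iodomethane, CI
Why: Williamson ether synthesis; the C3 hydroxyl of a flavonol is an acidic enol that iodomethane and potassium carbonate should O-methylate cleanly, and no other free hydroxyl is present.

**Compound list**
1 | 1,2,3,4-tetramethoxybenzene | COc1ccc(OC)c(OC)c1OC | starting material
2 | 1-bromo-2,3,4,5-tetramethoxybenzene | COc1cc(Br)c(OC)c(OC)c1OC | intermediate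
3 | pentamethoxybenzene | COc1cc(OC)c(OC)c(OC)c1OC | intermediate
4 | 3-phenylprop-2-ynoic acid (phenylpropiolic acid) | O=C(O)C#Cc1ccccc1 | starting material
5 | N-methoxy-N-methyl-3-phenylprop-2-ynamide | CON(C)C(=O)C#Cc1ccccc1 | intermediate
6 | (2,3,4,5,6-pentamethoxyphenyl)lithium (not isolated) | [Li]c1c(OC)c(OC)c(OC)c(OC)c1OC | intermediate
7 | lithium 1-[methoxy(methyl)amino]-1-(2,3,4,5,6-pentamethoxyphenyl)-3-phenylprop-2-yn-1-olate (racemic, not isolated) | [Li]OC(C#Cc1ccccc1)(N(C)OC)c1c(OC)c(OC)c(OC)c(OC)c1OC | intermediate
8 | 1-(2,3,4,5,6-pentamethoxyphenyl)-3-phenylprop-2-yn-1-one | COc1c(OC)c(OC)c(C(=O)C#Cc2ccccc2)c(OC)c1OC | intermediate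
9 | iodine monochloride | ClI | starting material
10 | 3-iodo-5,6,7,8-tetramethoxy-2-phenyl-4H-chromen-4-one | COc1c(OC)c(OC)c2c(=O)c(I)c(-c3ccccc3)oc2c1OC | intermediate
11 | (5,6,7,8-tetramethoxy-4-oxo-2-phenyl-4H-chromen-3-yl)magnesium chloride, LiCl complex (not isolated) | COc1c(OC)c(OC)c2c(=O)c([Mg]Cl)c(-c3ccccc3)oc2c1OC | intermediate
12 | dimethyl (5,6,7,8-tetramethoxy-4-oxo-2-phenyl-4H-chromen-3-yl)boronate (not isolated) | COB(OC)c1c(-c2ccccc2)oc2c(OC)c(OC)c(OC)c(OC)c2c1=O | intermediate
13 | 3-hydroxy-5,6,7,8-tetramethoxy-2-phenyl-4H-chromen-4-one | COc1c(OC)c(OC)c2c(=O)c(O)c(-c3ccccc3)oc2c1OC | intermediate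
14 | 3,5,6,7,8-pentamethoxy-2-phenyl-4H-chromen-4-one (3,5,6,7,8-pentamethoxyflavone) | COc1c(OC)c(OC)c2c(=O)c(OC)c(-c3ccccc3)oc2c1OC | target

**Step count**
Total steps: 7. Longest linear sequence: 6 (steps 1, 2, 4, 5, 6, 7); step 3 is a one-step side branch.

**Steps most likely to fail**

Step 5. Iodine monochloride may add across the triple bond without ring closure, leaving an open β-chloro-α-iodo enone, or it may oxidatively demethylate the para-related methoxyls of the ring faster than it activates the alkyne. The fallback separates ring closure from C3 functionalization; it sets out from 8 and comes back to the route at 12. Boron trichloride in CH2Cl2 at −78 → 0 °C, chelated between the carbonyl and one of the two equivalent ortho methoxyls, should remove a single methyl group and give 1-(2-hydroxy-3,4,5,6-tetramethoxyphenyl)-3-phenylprop-2-yn-1-one F1. Catalytic DMAP in DMF should then close the phenol onto the ynone by 6-endo-dig oxa-Michael addition to give 5,6,7,8-tetramethoxy-2-phenyl-4H-chromen-4-one F2. Deprotonation of F2 at C3 with LDA in THF at −78 °C gives 3-lithio-5,6,7,8-tetramethoxy-2-phenyl-4H-chromen-4-one F3 (not isolated), which is trapped with trimethyl borate to give 12 and oxidized as in step 6.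

Step 6. The C3-metalated flavone may ring-open by β-elimination of O1 to an alkynyl phenolate, the Grignard reagent may add to the pyranone instead of exchanging, or the organomagnesium may be protonated before borylation and return the deiodinated flavone. The fallback avoids any C3 carbanion; it sets out from 10 and comes back at the target 14. Ullmann-type copper-catalysed C–O coupling of the alkenyl iodide with methanol (CuI, 3,4,7,8-tetramethyl-1,10-phenanthroline, Cs2CO3, MeOH/toluene, 90 °C) should install the C3 methoxyl directly, so step 7 is no longer needed. This fallback makes no new compound (F0).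

Step 4. The liberated N,O-dimethylhydroxylamine or a second aryllithium may add in conjugate fashion to the ynone while the tetrahedral adduct collapses, or the di-ortho-substituted aryllithium may add too slowly to the amide. The fallback changes the electrophile and the oxidation level; it sets out from 3 and comes back at 8. Lithiation of 3 as in step 4 gives 6, which is added at −78 °C to commercial 3-phenylprop-2-ynal to give racemic 1-(2,3,4,5,6-pentamethoxyphenyl)-3-phenylprop-2-yn-1-ol F4. Oxidation of this benzylic and propargylic alcohol with activated MnO2 in CH2Cl2 should give 8.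

**Further compounds**
F1 | step 5 | 1-(2-hydroxy-3,4,5,6-tetramethoxyphenyl)-3-phenylprop-2-yn-1-one | COc1c(OC)c(OC)c(C(=O)C#Cc2ccccc2)c(O)c1OC
F2 | step 5 | 5,6,7,8-tetramethoxy-2-phenyl-4H-chromen-4-one | COc1c(OC)c(OC)c2c(=O)cc(-c3ccccc3)oc2c1OC
F3 | step 5 | 3-lithio-5,6,7,8-tetramethoxy-2-phenyl-4H-chromen-4-one | COc1c(OC)c(OC)c2c(=O)c([Li])c(-c3ccccc3)oc2c1OC
F0 | step 6 | none | none
F4 | step 4 | 1-(2,3,4,5,6-pentamethoxyphenyl)-3-phenylprop-2-yn-1-ol (racemic) | COc1c(OC)c(OC)c(C(O)C#Cc2ccccc2)c(OC)c1OC
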